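The numbers in the tables were generated by integration for an exercise; the scatter is artificial.

By 2.0 min, when you take over, each flask has to be read for its open intermediate, so this note says what you will find and what to leave alone.

| flask | substrate | reagent | free catalyst | remark | time |
|---|---|---|---|---|---|
| alder | 4.5 mM | 4.75 mM | 0.75 mM | run made earlier |  |
| larch | 20 mM | 4.75 mM | 0.75 mM | run made earlier |  |
| maple | 5 mM | 4.75 mM | 1.1 mM | run made earlier |  |
| Thursday's | 8.0 mM | 1.50 mM | 1.5 mM |  | 2.0 min |
| Friday's | 5.0 mM | 1.50 mM | 0.75 mM |  | 2.0 min |
| Monday's | 3.0 mM | 4.75 mM | 0.75 mM |  | 2.0 min |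
| Wednesday's | 5.0 mM | 4.75 mM | 0.75 mM |  | 2.0 min |
| Tuesday's | 15 mM | 4.75 mM | 0.75 mM |  | 2.0 min |

- alder (time / s: open intermediate / %, product / %, substrate / %): 15.0: 34.4, 16.2, 44.0; 30.0: 33.2, 31.8, 27.7; 50.0: 29.2, 47.6, 14.0; 60.0: 28.7, 53.8, 10.2; 80.0: 22.2, 61.5, 5.2
- larch (time / s: open intermediate / %, product / %, substrate / %): 15.0: 31.1, 8.4, 60.6; 30.0: 32.7, 10.2, 49.7; 50.0: 36.4, 14.8, 44.4; 60.0: 38.8, 16.4, 42.8; 80.0: 41.8, 19.0, 36.4
- maple (time / s: open intermediate / %, product / %, substrate / %): 15.0: 33.1, 23.0, 31.9; 30.0: 29.3, 41.7, 17.3; 50.0: 22.8, 57.7, 6.8; 60.0: 21.8, 64.7, 3.0; 80.0: 15.4, 71.0, 0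

(standard deviation of a reading: 1 percentage point)

* the flasks by amount of open intermediate, in percent of the substrate charged, highest first, at 2.0 min (Thursday's / Friday's / Monday's / Wednesday's / Tuesday's)
* the same order at 8.0 min (Thursday's / Friday's / Monday's / Wednesday's / Tuesday's)
* the amount of open intermediate, in percent of the substrate charged of the flask you put first, at 2.0 min
* the amount of open intermediate, in percent of the substrate charged of the flask you put last, at 2.0 min

- the analysis behind the earlier runs scatters by 1 percentage point, standard deviation

In larch, open intermediate reached 8.36 mM at the last reading, more than the 4.75 mM of reagent charged, so substrate opens without reagent; and 0.560 mM of material was unaccounted for there, against 0.75 mM of catalyst, so I take the catalyst to hold some of it. If each product costs one reagent and each catalyst holds one open intermediate, a flask charged with more substrate than its reagent and catalyst together keeps that excess as open intermediate once its substrate has opened. In Thursday's that excess is 62.5 % of the substrate charged, and this is the stranded share: substrate charge less reagent charge less catalyst charge, over substrate charge. Reagent is the limiting reagent in Thursday's, 1.50 mM against 8.0 mM of substrate, so don't touch its charge, since the stranded share moves with it. Tuesday's stranded share is 63.3 % and Friday's 55.0 %, while Monday's and Wednesday's hold more reagent and catalyst than substrate, so I expect their open intermediate to fall. Unopened substrate still comes off the stranded share, and Thursday's has more catalyst than Tuesday's for less substrate, so I expect Thursday's first at 2.0 min, but below 62.5 %.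

The forecast, which has product formed “consuming reagent one-for-one”, gives Thursday's > Friday's > Tuesday's > Wednesday's > Monday's at 2.0 min and Thursday's > Tuesday's > Friday's > Wednesday's > Monday's at 8.0 min, with 63 % (55 % to 70 %) in the first flask and 2 % (0.5 % to 6 %) in the last; its top sits at my stranded share, where I go lower.

The flasks come out Thursday's > Friday's > Tuesday's > Wednesday's > Monday's at 2.0 min and Thursday's > Tuesday's > Friday's > Wednesday's > Monday's at 8.0 min, with 57.5 % of open intermediate in Thursday's and 3.90 % in Monday's at 2.0 min.

    substrate + free catalyst → free catalyst + open intermediate (k = 92.0 /M/s)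
    free catalyst + open intermediate ⇌ catalyst intermediate (K = 2200 /M, k = 120 /M/s)
    reagent + catalyst intermediate → free catalyst + product (k = 100 /M/s)
    reagent ⇌ dormant form (K = 1.70, k = 0.0670 /s)

Thursday's at 2.00 min still holds 7.38 % of its substrate, and its stranded share less that is 55.1 %, against the 57.5 % of open intermediate found and the forecast's 63 %; by 20.0 min the open intermediate of Thursday's stands at 64.0 %. A neighbour of Monday's flask, charged instead with 12 mM of substrate, so that its reagent is 0.396 equiv, has a stranded share of 54.2 %; less its 18 % of unopened substrate that is 36.2 %, and this neighbour holds 42.2 % of open intermediate at 2.00 min, with dormant form at 0.455 mM, a quantity equal to 3.79 % of its substrate charge.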